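Readings and results come from a simulation with made-up constants, noise included.

Percent of the G charged was the unit of the readings, so runs with different charges could be laid side by side.

| setting | epsilon | theta | zeta | flask |
|---|---|---|---|---|
| G | 10 mM | 10 mM | 20 mM | 10 mM |
| X | 0.67 µM | 1.5 µM | 1 µM | 1.0 µM |
| remark | run made earlier | run made earlier | run made earlier |  |

| run | time / min | Z / % | G / % |
|---|---|---|---|
| epsilon | 20.0 | 30 | 22 |
| epsilon | 40.0 | 44 | 4 |
| epsilon | 50.0 | 47 | 4 |
| epsilon | 80.0 | 49 | 2 |
| theta | 20.0 | 57 | 9 |
| theta | 40.0 | 62 | 1 |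
| theta | 50.0 | 64 | 0 |
| theta | 80.0 | 61 | 1 |
| zeta | 6.00 | 6 | 47 |
| zeta | 12.0 | 20 | 26 |
| zeta | 30.0 | 35 | 7 |
| zeta | 80.0 | 40 | 0 |

(scatter of a reading: 1.5 percentage points)



- factor on the rate of making Z when 10 % of the G are converted if X is charged twice over
- factor on the rate when 10 % of the G are converted if X is charged at 5.0 µM instead

In the epsilon run at 80.0 min, Z and G summed to 51.0 %, so G was going somewhere besides Z. The epsilon and theta runs shared a [G] of 10 mM but differed in [X], so I held them against each other at 20.0 min, where Z stood at 30 % and 57 %.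

From that pair the catalyst order came to 0.796, give or take 0.0701 from the scatter. I defined it, as an apparent order in X, as the logarithm of the ratio of two Z readings over the logarithm of the ratio of their [X] charges, at equal [G] and equal time. But those readings stood far past 10 % conversion, so I carried it forward as a reading. It gave me 1.74 for doubling and 3.60 at 5.0 µM.

The forecast gave 1.7 and 3.4, “assuming the order holds on extrapolation”; at 5.0 µM my figure was higher than the forecast's.

The flask gave 1.86 for doubling and 3.97 at 5.0 µM.

    2 G → E (k = 0.0620 M⁻¹ s⁻¹)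
    X ⇌ Q (K = 9.80, k = 0.00450 s⁻¹)
    G + Q → Z + Q, rate k3*[G]*[Q]/(1 + ([G]/Km3)) (12.0 mM, k = 1600 M⁻¹ s⁻¹)

The flask reached 10 % conversion at 1.33 min, sooner than the relaxation half-life of X and Q by the step X ⇌ Q alone, 2.33 min. In the flask, doubling read back as a catalyst order of 0.895 against my 0.796, and the charge of 5.0 µM read back as 0.857.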